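**Retrosynthetic overview**
1. The tetronic acid ring is closed last by Dieckmann cyclisation of an (S)-α-propanoyloxy methyl ester; C5 comes from methyl (S)-glycidate.
2. Key disconnection C10–C11: a Ni/pybox enantioconvergent radical sp3–sp3 coupling of a racemic pentadienyl chloride (C11–C18 plus lactam) with a homoallylic alkylzinc (C5–C10). It sets C11 and joins the two halves.
3. East half: the pyrrolinone is made first (hept-6-ynal + glyoxylic acid → hydroxybutenolide → reductive amination/lactamisation with isopentylamine); the 14E alkene comes from Zr-carboalumination, with the alane trapped by crotonaldehyde.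
4. West half: the 7Z alkene comes from a Stork–Zhao iodo-olefination; C6–C7 from Cu-catalysed alkenyl opening of the glycidate.
5. Ring order: butenolide → pyrrolinone (steps 2–3), tetronic acid (step 10).

Locants: lactone C2(=O), C3(Me), C4(OH), C5; chain C6–C18; the target is 5S, 7Z, 11S, 12E, 14E.
Assumptions: 3-(tert-butyldimethylsilyloxy)propanal is purchased as such. The pybox antipode that gives 11S is fixed by a model coupling, since I cannot state the sense of induction from memory; both antipodes are accessible.

**Step 1**
Reactants: 1 hept-6-yn-1-ol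
Product: 2 hept-6-ynal
Conditions: TEMPO (5 mol %), PhI(OAc)2, CH2Cl2, rt
Reagents that add atoms: none
Why: TEMPO/BAIB oxoammonium oxidation stops at the aldehyde and leaves the terminal alkyne untouched; 2 is used without storage.

**Step 2**
Reactants: 2 hept-6-ynal; 3 glyoxylic acid (50 % aq.)
Product: 4 5-hydroxy-4-(pent-4-yn-1-yl)furan-2(5H)-one (racemic lactol)
Conditions: morpholine (1 equiv), heptane/H2O, 45 °C; then conc. HCl, rt
Reagents that add atoms: water, O (the lactol OH arrives on hydrolysis of the 5-morpholino intermediate)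
Why: Enamine-mediated aldol-type condensation of the aldehyde α-carbon with glyoxylic acid, then lactolisation, is the standard entry to 4-alkyl-5-hydroxybutenolides; the lactol centre is removed in step 3.

**Step 3**
Reactants: 4; 5 3-methylbutan-1-amine
Product: 6 1-(3-methylbutyl)-4-(pent-4-yn-1-yl)-1,5-dihydro-2H-pyrrol-2-one
Conditions: NaBH(OAc)3, AcOH, CH2Cl2, rt; then 40 °C
Reagents that add atoms: none
Why: Reductive amination of the ring-opened (Z)-formyl-acrylic acid, then spontaneous lactamisation of the cis amino acid, gives the N-alkyl 4-substituted 3-pyrrolin-2-one.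

**Step 4**
Reactants: 6; 7 (E)-crotonaldehyde
Product: 8 4-[(4E,7E)-6-hydroxy-4-methylnona-4,7-dien-1-yl]-1-(3-methylbutyl)-1,5-dihydro-2H-pyrrol-2-one (racemic carbinol)
Conditions: Me3Al (4 equiv), Cp2ZrCl2 (0.5 equiv), CH2Cl2, 0 °C → rt; then 7 (3 equiv), −78 → 0 °C
Reagents that add atoms: trimethylaluminium, C[Al](C)C (CH3)
Why: Negishi Zr-catalysed syn-methylalumination puts Me on the internal carbon and Al on the terminus, which fixes 14E, and the alkenylalane then adds 1,2 to the enal; the tertiary lactam only ties up one equivalent of Me3Al, and the carbinol centre is erased in step 9.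

**Step 5**
Reactants: 8
Product: 9 4-[(4E,6E)-8-chloro-4-methylnona-4,6-dien-1-yl]-1-(3-methylbutyl)-1,5-dihydro-2H-pyrrol-2-one (racemic)
Conditions: MsCl, s-collidine, LiCl, DMF, 0 °C; cold work-up, used at once
Reagents that add atoms: lithium chloride, [Li+].[Cl-] (Cl)
Why: Collington–Meyers chlorination; the bis-allylic mesylate ionises and chloride returns at the less hindered methyl-bearing terminus (SN1/SN2′) to give the conjugated secondary chloride, and any regioisomeric chloride funnels to the same radical in step 9.

**Step 6**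
Reactants: 10 3-[(tert-butyldimethylsilyl)oxy]propanal
Product: 11 tert-butyl{[(3Z)-4-iodopent-3-en-1-yl]oxy}dimethylsilane
Conditions: EtPPh3I, n-BuLi, THF; I2, −78 °C; NaHMDS, −20 °C; then 10, −78 °C → rt
Reagents that add atoms: ethyltriphenylphosphonium iodide, CC[P+](c1ccccc1)(c1ccccc1)c1ccccc1.[I-] (C–CH3); iodine, II (I)
Why: Stork–Zhao α-iodo Wittig olefination gives the (Z)-2-iodo-2-alkene (I cis to the chain), which pre-sets the 7Z geometry.

**Step 7**
Reactants: 11; 12 methyl (S)-oxirane-2-carboxylate (methyl (S)-glycidate); 13 propanoyl chloride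
Product: 14 methyl (2S,4Z)-7-[(tert-butyldimethylsilyl)oxy]-4-methyl-2-(propanoyloxy)hept-4-enoate
Conditions: t-BuLi (2 equiv), Et2O, −78 °C; MgBr2·OEt2; CuI (10 mol %), 12, THF, −40 °C; then 13, −40 → 0 °C
Reagents that add atoms: none
Why: Li–I exchange and transmetalation retain alkene geometry; Cu-catalysed Grignard epoxide opening occurs at the CH2 terminus, so the glycidate stereocentre is untouched and becomes C5 (S); the magnesium alkoxide is O-acylated in the same pot.

**Step 8**
Reactants: 14
Product: 15 methyl (2S,4Z)-7-bromo-4-methyl-2-(propanoyloxy)hept-4-enoate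
Conditions: Ph3P·Br2, CH2Cl2, 0 °C → rt
Reagents that add atoms: triphenylphosphine dibromide, BrP(Br)(c1ccccc1)(c1ccccc1)c1ccccc1 (Br)
Why: Direct silyl ether → bromide conversion via an alkoxyphosphonium and SN2 at the primary carbon, under neutral conditions that spare both esters, the alkene and C5.

**Step 9 (key step)**
Reactants: 15 (1.5 equiv, as its alkylzinc bromide); 9 (1.0 equiv)
Product: 16 methyl (2S,4Z,8S,9E,11E)-4,8,12-trimethyl-15-[1-(3-methylbutyl)-5-oxo-2,5-dihydro-1H-pyrrol-3-yl]-2-(propanoyloxy)pentadeca-4,9,11-trienoate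
Conditions: 15, Zn dust, I2 (5 mol %), DMA, 70 °C; then 9, NiCl2·glyme (10 mol %), 2,6-bis[4-(2-phenylethyl)-4,5-dihydrooxazol-2-yl]pyridine (12 mol %, single enantiomer), NaCl (4 equiv), DMF/DMA 1:1, −10 °C
Reagents that add atoms: none
Why: Proposed new method: this is a vinylogous extension of the Ni/pybox enantioconvergent Negishi coupling of racemic secondary allylic chlorides with primary alkylzinc halides (closest known reaction); Ni(I) abstracts Cl from either enantiomer or regioisomer of 9 to give one planar pentadienyl radical, which is captured by the chiral (pybox)Ni(II)–alkyl and reductively eliminates at the less hindered methyl-bearing terminus, keeping the trisubstituted diene conjugated, so the ligand sets C11 (S), and the 14E geometry should survive because rotation about the terminal bond of a pentadienyl radical (my estimate ≥ 15 kcal/mol) is slower than capture at −10 °C.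

**Step 10**
Reactants: 16
Product: 17 (5S)-4-hydroxy-3-methyl-5-{(2Z,6S,7E,9E)-2,6,10-trimethyl-13-[1-(3-methylbutyl)-5-oxo-2,5-dihydro-1H-pyrrol-3-yl]trideca-2,7,9-trien-1-yl}furan-2(5H)-one
Conditions: LiHMDS (3 equiv), THF, −78 °C; 1 M HCl quench
Reagents that add atoms: none
Why: Dieckmann cyclisation: the propanoate enolate attacks the methyl ester and expels methoxide to give the 3-methyltetronic acid; C5 is not part of the enolate and the product tetronate anion resists further deprotonation, while any lactam γ-deprotonation reverts to the conjugated pyrrolinone on acidic quench.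

**Compound list**
1 | hept-6-yn-1-ol | C#CCCCCCO | starting material
2 | hept-6-ynal | C#CCCCCC=O | intermediate
3 | glyoxylic acid | OC(=O)C=O | starting material
4 | 5-hydroxy-4-(pent-4-yn-1-yl)furan-2(5H)-one (racemic) | C#CCCCC1=CC(=O)OC1O | intermediate
5 | 3-methylbutan-1-amine | CC(C)CCN | starting material
6 | 1-(3-methylbutyl)-4-(pent-4-yn-1-yl)-1,5-dihydro-2H-pyrrol-2-one | C#CCCCC1=CC(=O)N(CCC(C)C)C1 | intermediate
7 | (E)-but-2-enal (crotonaldehyde) | C/C=C/C=O | starting material
8 | 4-[(4E,7E)-6-hydroxy-4-methylnona-4,7-dien-1-yl]-1-(3-methylbutyl)-1,5-dihydro-2H-pyrrol-2-one (racemic) | C/C=C/C(O)/C=C(\C)CCCC1=CC(=O)N(CCC(C)C)C1 | intermediate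
9 | 4-[(4E,6E)-8-chloro-4-methylnona-4,6-dien-1-yl]-1-(3-methylbutyl)-1,5-dihydro-2H-pyrrol-2-one (racemic) | CC(Cl)/C=C/C=C(\C)CCCC1=CC(=O)N(CCC(C)C)C1 | intermediate
10 | 3-[(tert-butyldimethylsilyl)oxy]propanal | O=CCCO[Si](C)(C)C(C)(C)C | starting material
11 | tert-butyl{[(3Z)-4-iodopent-3-en-1-yl]oxy}dimethylsilane | C/C(I)=C/CCO[Si](C)(C)C(C)(C)C | intermediate
12 | methyl (S)-oxirane-2-carboxylate | COC(=O)[C@@H]1CO1 | starting material
13 | propanoyl chloride | CCC(Cl)=O | starting material
14 | methyl (2S,4Z)-7-[(tert-butyldimethylsilyl)oxy]-4-methyl-2-(propanoyloxy)hept-4-enoate | COC(=O)[C@H](C/C(C)=C\CCO[Si](C)(C)C(C)(C)C)OC(=O)CC | intermediate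
15 | methyl (2S,4Z)-7-bromo-4-methyl-2-(propanoyloxy)hept-4-enoate | COC(=O)[C@H](C/C(C)=C\CCBr)OC(=O)CC | intermediate
16 | methyl (2S,4Z,8S,9E,11E)-4,8,12-trimethyl-15-[1-(3-methylbutyl)-5-oxo-2,5-dihydro-1H-pyrrol-3-yl]-2-(propanoyloxy)pentadeca-4,9,11-trienoate | COC(=O)[C@H](C/C(C)=C\CC[C@H](C)/C=C/C=C(\C)CCCC1=CC(=O)N(CCC(C)C)C1)OC(=O)CC | intermediate
17 | (5S)-4-hydroxy-3-methyl-5-{(2Z,6S,7E,9E)-2,6,10-trimethyl-13-[1-(3-methylbutyl)-5-oxo-2,5-dihydro-1H-pyrrol-3-yl]trideca-2,7,9-trien-1-yl}furan-2(5H)-one | CC1=C(O)[C@H](C/C(C)=C\CC[C@H](C)/C=C/C=C(\C)CCCC2=CC(=O)N(CCC(C)C)C2)OC1=O | target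

**Totals**
Total steps: 10. Longest linear sequence: 7 (steps 1–5, 9, 10); the west arm is steps 6–8.

**Three steps most likely to fail**
1. Step 9 (with the labile chloride from step 5). Risks are coupling at C13 (skipped diene), low ee on a pentadienyl rather than simple allyl system, and decomposition of 9. Fallback: split the event. Run the same Ni/pybox coupling of the zinc reagent from 15 with the stable racemic (E)-(3-chlorobut-1-en-1-yl)trimethylsilane, iododesilylate the product (NIS) to the (E)-vinyl iodide, and join it to the alkenylalane from 6 by Pd-catalysed Negishi coupling. This replaces steps 4, 5 and 9 with three steps of closer precedent.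
2. Step 4. The Lewis-basic lactam may stall the carboalumination, or methyl may compete with alkenyl transfer to the aldehyde. Fallback: carboaluminate and iodinate hept-6-yn-1-ol first (free alkynols are well precedented), build the lactam on the (E)-vinyl iodide by steps 1–3, then make 8 by Nozaki–Hiyama–Kishi (CrCl2/NiCl2) addition to crotonaldehyde.
3. Step 10. LiHMDS may erode C5 or cause side reactions of the lactam dienolate. Fallback: close the tetronic acid before the fragment union. Cyclise 14, mask the tetronic acid as its 4-O-MOM ether, carry that through steps 8 and 9, and unmask with mild acid at the end.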